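**Remarks on the chemistry (assumptions)**
- Locants: the oxabicycle is numbered as 1-benzoxepine (O1, C2–C5, C5a, C6–C9, C9a), the carbobicycle as azulene (C1–C3, C3a, C4–C8, C8a).
- Commercial (4S)-limonene 1,2-oxide is a cis/trans mixture; both isomers give the same keto aldehyde in step 12.
- The ketoreductase of step 4 is taken from a commercial panel, screened for the (2R,3R) product.

## Retrosynthetic overview
1. The bond between hydroazulene C5 and the linker CH2 is cut as an anti-SN2′ allylic substitution: an alkyl-9-BBN (from a vinyl group on benzoxepine C6) attacks a hydroazulene C7 phosphate with a C5=C6 alkene.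
2. The feature that allows this: in the seven-membered carbocycle the linker-bearing methine C5 lies between quaternary C4 and the C6(Me)=C7H double bond, so it is allylic. Moving the alkene to C5=C6 with a leaving group on C7 makes C5 the γ-carbon; the CH2CH2 linker is a hydroborated vinyl group.
3. Benzoxepine half: cyclohexane first (2-methylcyclohexane-1,3-dione, enzymatic desymmetrisation), then the oxepane (7-exo alkoxymercuration), then C6/C7 (alkenyl oxirane, palladium/formate).
4. Hydroazulene half: cyclopentene first (aldol condensation of the keto aldehyde from (4S)-limonene oxide), then the seven-membered ring (hydrogen-atom-transfer radical closure onto an enone), then ring fusion and carbinol.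
5. Global desilylation ends the route.

Key step: step 23

## Route

**Benzoxepine half (steps 1–11)**

Step 1
Reactants: 1 2-methylcyclohexane-1,3-dione; 2 acrolein
Product: 3 3-(1-methyl-2,6-dioxocyclohexyl)propanal
Conditions: H2O, 25 °C
Reagents that add atoms: none
Why: Michael addition of the acidic 1,3-dione to acrolein should proceed in water without base and builds the quaternary carbon (later C5a), which is not yet a stereocentre because the dione is still symmetric.

Step 2
Reactants: 3 3-(1-methyl-2,6-dioxocyclohexyl)propanal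
Product: 4 (S)-2-(3-hydroxy-4-methylpent-4-en-1-yl)-2-methylcyclohexane-1,3-dione
Conditions: 2-bromopropene, CrCl2, NiCl2 (cat.), chiral oxazoline–sulfonamide ligand, Et3N, THF, 25 °C
Reagents that add atoms: 2-bromopropene, CC(Br)=C
Why: Asymmetric Nozaki–Hiyama–Kishi alkenylation should add the alkenylchromium species to the aldehyde only, leaving both ketones, and the chiral ligand on chromium should select the aldehyde face that gives the (S)-carbinol (later C3).

Step 3
Reactants: 4 (S)-2-(3-hydroxy-4-methylpent-4-en-1-yl)-2-methylcyclohexane-1,3-dione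
Product: 5 (S)-2-[3-(tert-butyldimethylsilyloxy)-4-methylpent-4-en-1-yl]-2-methylcyclohexane-1,3-dione
Conditions: TBSCl, imidazole, DMF, 25 °C
Reagents that add atoms: tert-butyldimethylsilyl chloride, CC(C)(C)[Si](C)(C)Cl
Why: Silyl ether formation masks the carbinol (no hemiketal with the ketones) for steps 4–10 and creates no stereocentre.

Step 4
Reactants: 5 (S)-2-[3-(tert-butyldimethylsilyloxy)-4-methylpent-4-en-1-yl]-2-methylcyclohexane-1,3-dione
Product: 6 (2R,3R)-3-hydroxy-2-methyl-2-[(3S)-3-(tert-butyldimethylsilyloxy)-4-methylpent-4-en-1-yl]cyclohexan-1-one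
Conditions: ketoreductase (NADPH-dependent, anti-Prelog), NADP+ (cat.), i-PrOH, phosphate buffer pH 7, DMSO, 30 °C
Reagents that add atoms: none
Why: Ketoreductase-catalysed desymmetrising reduction of a 2,2-disubstituted cyclohexane-1,3-dione should pick one diastereotopic carbonyl and one face, fixing the carbinol (R) and the quaternary carbon (R) with the hydroxyl cis to the side chain, as the cis-fused oxepane needs.

Step 5
Reactants: 6 (2R,3R)-3-hydroxy-2-methyl-2-[(3S)-3-(tert-butyldimethylsilyloxy)-4-methylpent-4-en-1-yl]cyclohexan-1-one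
Product: 8 (3S,5aR,9aR)-3-(tert-butyldimethylsilyloxy)-2,2,5a-trimethyloctahydro-1-benzoxepin-6(2H)-one, via organomercury trifluoroacetate 7 (not isolated)
Conditions: Hg(OCOCF3)2, NaHCO3, CH2Cl2, 0 °C; then Bu3SnH, 25 °C
Reagents that add atoms: none
Why: Intramolecular Markovnikov alkoxymercuration (7-exo-trig) of the 1,1-disubstituted alkene by the ring hydroxyl, then radical demercuration, should close the oxepane at the tertiary carbon only; that carbon then carries two methyl groups and is no stereocentre.

Step 6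
Reactants: 8 (3S,5aR,9aR)-3-(tert-butyldimethylsilyloxy)-2,2,5a-trimethyloctahydro-1-benzoxepin-6(2H)-one
Product: 9 (3S,5aR,9aR)-3-(tert-butyldimethylsilyloxy)-2,2,5a,7-tetramethyloctahydro-1-benzoxepin-6(2H)-one (C7 epimers)
Conditions: LiN(iPr)2, THF, −78 °C; MeI, −78 → 0 °C
Reagents that add atoms: iodomethane, CI
Why: Enolate alkylation can occur only at C7 because the other α-carbon (C5a) is quaternary; the C7 configuration is irrelevant since C7 becomes sp2 in step 7.

Step 7
Reactants: 9 (3S,5aR,9aR)-3-(tert-butyldimethylsilyloxy)-2,2,5a,7-tetramethyloctahydro-1-benzoxepin-6(2H)-one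
Product: 10 (3S,5aR,9aR)-3-(tert-butyldimethylsilyloxy)-2,2,5a,7-tetramethyl-2,3,4,5,5a,8,9,9a-octahydro-1-benzoxepin-6-yl trifluoromethanesulfonate
Conditions: KN(SiMe3)2, THF, −78 °C; PhNTf2, −78 → 25 °C
Reagents that add atoms: N-phenylbis(trifluoromethanesulfonimide), O=S(=O)(N(c1ccccc1)S(=O)(=O)C(F)(F)F)C(F)(F)F
Why: O-triflation of the only possible (tetrasubstituted) enolate, as for 2,2,6-trisubstituted cyclohexanones, gives the enol triflate without touching a stereocentre.

Step 8
Reactants: 10 enol triflate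
Product: 11 tert-butyl{[(3S,5aS,9aR)-6-ethenyl-2,2,5a,7-tetramethyl-2,3,4,5,5a,8,9,9a-octahydro-1-benzoxepin-3-yl]oxy}dimethylsilane
Conditions: tributyl(vinyl)stannane, Pd(PPh3)4 (5 mol%), LiCl, THF, 65 °C
Reagents that add atoms: tributyl(vinyl)stannane, C=C[Sn](CCCC)(CCCC)CCCC
Why: Stille coupling of a hindered cyclohexenyl triflate with a vinylstannane is well precedented and installs both linker carbons as a vinyl group; no stereocentre is formed.

Step 9
Reactants: 11 vinyl diene
Product: 12 (3S,5aR,6S,7R,9aR)-6,7-epoxide of 11 (oxirane oxygen cis to the C5a methyl group)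
Conditions: mCPBA, NaHCO3, CH2Cl2, −20 °C
Reagents that add atoms: 3-chloroperbenzoic acid, OOC(=O)c1cccc(Cl)c1
Why: Prilezhaev epoxidation should take the tetrasubstituted, most electron-rich ring alkene rather than the vinyl group, on the face of the angular C5a methyl and anti to the pseudo-axial C5 methylene of the cis-fused oxepane, which places the later C7 oxygen trans to the oxepane oxygen.

Step 10
Reactants: 12 alkenyl oxirane
Product: 13 (3S,5aS,6S,7R,9aR)-3-(tert-butyldimethylsilyloxy)-6-ethenyl-2,2,5a,7-tetramethyldecahydro-1-benzoxepin-7-ol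
Conditions: Pd2(dba)3·CHCl3 (cat.), n-Bu3P, HCO2H, Et3N, 1,4-dioxane, 25 °C
Reagents that add atoms: none
Why: Palladium-catalysed hydrogenolysis of an alkenyl oxirane with formate (Tsuji–Trost-type ionisation, then hydride transfer from the metal): zerovalent palladium opens the allylic C6–O bond with inversion and delivers hydride to the more substituted allyl terminus C6 on the face opposite the departed oxygen, so C6–H ends trans to the retained tertiary C7 hydroxyl and the vinyl group survives.

Step 11
Reactants: 13 homoallylic tertiary alcohol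
Product: 14 7-O-triethylsilyl ether of 13
Conditions: TESOTf, 2,6-lutidine, CH2Cl2, 0 °C
Reagents that add atoms: triethylsilyl trifluoromethanesulfonate, CC[Si](CC)(CC)OS(=O)(=O)C(F)(F)F
Why: Silyl triflate silylation of the hindered tertiary alcohol keeps it from consuming borane and alkoxide in step 23; no stereocentre is affected.

**Hydroazulene half (steps 12–22)**

Step 12
Reactants: 15 (4S)-limonene 1,2-oxide
Product: 16 (3S)-6-oxo-3-(prop-1-en-2-yl)heptanal
Conditions: H5IO6, THF/H2O, 25 °C
Reagents that add atoms: water, O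
Why: Periodic acid hydrates the oxirane and cleaves the resulting 1,2-diol (Malaprade glycol cleavage) to the keto aldehyde; the isopropenyl-bearing stereocentre is untouched, so both oxirane isomers converge.

Step 13
Reactants: 16 (3S)-6-oxo-3-(prop-1-en-2-yl)heptanal
Product: 17 (5R)-2-methyl-5-(prop-1-en-2-yl)cyclopent-1-ene-1-carbaldehyde
Conditions: piperidine, AcOH, toluene, 80 °C
Reagents that add atoms: none
Why: Intramolecular aldol condensation (aldehyde enamine onto the methyl ketone, then dehydration) closes the five-membered ring and forms no new stereocentre.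

Step 14
Reactants: 17 cyclopentene carbaldehyde
Product: 18 [(5R)-2-methyl-5-(prop-1-en-2-yl)cyclopent-1-en-1-yl]methanol
Conditions: NaBH4, CeCl3·7H2O, MeOH, 0 °C
Reagents that add atoms: none
Why: Luche 1,2-reduction of the enal gives the primary allylic alcohol without conjugate reduction; no stereocentre is formed.

Step 15
Reactants: 18 allylic alcohol
Product: 19 (5R)-1-(chloromethyl)-2-methyl-5-(prop-1-en-2-yl)cyclopent-1-ene
Conditions: N-chlorosuccinimide, Me2S, CH2Cl2, −20 → 0 °C
Reagents that add atoms: N-chlorosuccinimide, ClN1C(=O)CCC1=O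
Why: Corey–Kim chlorination converts the primary allylic alcohol to the chloride by SN2 at CH2 under neutral conditions, without allylic transposition.

Step 16
Reactants: 19 allylic chloride
Product: 20 3-methyl-1-[(5R)-2-methyl-5-(prop-1-en-2-yl)cyclopent-1-en-1-yl]but-3-en-2-one
Conditions: CO (3 atm), tributyl(prop-1-en-2-yl)stannane, Pd2(dba)3 (cat.), PPh3, THF, 50 °C
Reagents that add atoms: carbon monoxide, [C-]#[O+]; tributyl(prop-1-en-2-yl)stannane, CC(=C)[Sn](CCCC)(CCCC)CCCC
Why: Carbonylative Stille coupling (oxidative addition of the allylic chloride, CO insertion at the primary terminus, transmetallation with the alkenylstannane) gives the allyl isopropenyl ketone, that is C7 with its oxygen and C6 with its methyl group, without forming a stereocentre.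

Step 17
Reactants: 20 dienone
Product: 21 (3aR)-1,4,4,6-tetramethyl-2,3,3a,4,5,6-hexahydroazulen-7(8H)-one (C6 epimers)
Conditions: Fe(acac)3, PhSiH3, EtOH/(CH2OH)2, 60 °C, high dilution
Reagents that add atoms: none
Why: Metal-hydride hydrogen-atom transfer to the electron-rich isopropenyl group gives the tertiary radical, which should close 7-endo-trig onto the terminal CH2 of the enone (Giese-type reductive olefin coupling); this builds quaternary C4 and the seven-membered ring at once, and the C6 epimers converge in step 20.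

Step 18
Reactants: 21 bicyclic β,γ-unsaturated ketone
Product: 23 (1S,3aR)-1-hydroxy-1,4,4,6-tetramethyl-2,3,3a,4,5,6-hexahydroazulen-7(1H)-one, via epoxy ketone 22 (not isolated)
Conditions: mCPBA, NaHCO3, CH2Cl2, 0 °C; then Et3N, 25 °C
Reagents that add atoms: 3-chloroperbenzoic acid, OOC(=O)c1cccc(Cl)c1
Why: Prilezhaev epoxidation of the tetrasubstituted alkene on the face of the C3a hydrogen (away from gem-dimethyl C4), then base-induced β-elimination of the β,γ-epoxy ketone, opens the oxirane to the γ-hydroxy enone; the retained C1–O bond sets the tertiary carbinol with hydroxyl and C3a–H on the same face.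

Step 19
Reactants: 23 γ-hydroxy enone
Product: 24 (1S,3aS,8aS)-1-hydroxy-1,4,4,6-tetramethyloctahydroazulen-7(1H)-one (C6 epimers)
Conditions: H2 (1 atm), [Ir(cod)(PCy3)(py)]PF6 (cat.), CH2Cl2, 25 °C
Reagents that add atoms: none
Why: Hydroxyl-directed homogeneous hydrogenation should deliver hydrogen to C8a from the face of the C1 hydroxyl, which is also the open face opposite C4, giving the cis ring fusion and leaving the ketone alone.

Step 20
Reactants: 24 hydroxy ketone
Product: 26 (1S,3aS,8aS)-1,4,4,6-tetramethyl-1-(triethylsilyloxy)-2,3,3a,4,8,8a-hexahydroazulen-7(1H)-one, via bis(triethylsilyl) enol ether 25 (not isolated)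
Conditions: TESOTf, Et3N, CH2Cl2, 0 → 25 °C; then Pd(OAc)2, MeCN, 25 °C
Reagents that add atoms: triethylsilyl trifluoromethanesulfonate, CC[Si](CC)(CC)OS(=O)(=O)C(F)(F)F
Why: Silyl triflate/amine silylation protects the tertiary alcohol and, under equilibrating conditions, forms the more substituted C6=C7 silyl enol ether, whose Saegusa–Ito oxidation gives the 6-methyl enone; no stereocentre is touched and the C6 epimers converge.

Step 21
Reactants: 26 enone
Product: 27 (1S,3aS,7R,8aS)-1,4,4,6-tetramethyl-1-(triethylsilyloxy)-1,2,3,3a,4,7,8,8a-octahydroazulen-7-ol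
Conditions: NaBH4, CeCl3·7H2O, MeOH, −78 °C
Reagents that add atoms: none
Why: Luche 1,2-reduction should add hydride from the convex face (that of the ring-fusion hydrogens, away from the inward-pointing C1 methyl group), giving the (7R)-alcohol with the hydroxyl on the concave face.

Step 22
Reactants: 27 allylic alcohol
Product: 28 diethyl (1S,3aS,7S,8aS)-1,4,4,6-tetramethyl-1-(triethylsilyloxy)-1,2,3,3a,4,7,8,8a-octahydroazulen-7-yl phosphate
Conditions: (EtO)2P(O)OH, PPh3, DIAD, THF, 0 → 25 °C
Reagents that add atoms: diethyl hydrogen phosphate, CCOP(=O)(O)OCC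
Why: Mitsunobu substitution with the dialkyl phosphate as acidic pronucleophile inverts C7, so the phosphate ends on the convex face, opposite the face from which the alkyl group must enter C5.

**Union and end (steps 23–24)**

Step 23
Reactants: 14 vinyl benzoxepine; 28 allylic phosphate
Product: 30 tris-silyl ether of the target (3-O-TBS and 7-O-TES on the benzoxepine; 1-O-TES on the hydroazulene), via B-alkyl-9-BBN 29 (not isolated)
Conditions: 14, (9-BBN-H)2, THF, 60 °C; then 28, CuOAc (10 mol%), KOt-Bu, THF, 60 °C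
Reagents that add atoms: none
Why: This is a copper-catalysed γ-selective allyl–alkyl coupling (anti-SN2′ allylic substitution), closest to the known CuOAc/alkoxide coupling of alkyl-9-BBN reagents with cyclic and acyclic allylic phosphates: 9-BBN adds anti-Markovnikov to the vinyl group of 14, KOt-Bu turns 29 into a borate that passes the primary alkyl group to monovalent copper, and the alkylcopper adds oxidatively to the γ-carbon C5 of 28 anti to the phosphate, giving a trivalent allylcopper species that eliminates reductively at that carbon. No ring is closed. The one new stereocentre, hydroazulene C5 (R), is controlled by the C7 phosphate through 1,3-anti chirality transfer: the phosphate sits on the face of the ring-fusion hydrogens, so the chain enters from the opposite face. The step needs γ- over α-attack and anti over syn delivery; a phosphate leaving group with a bulky alkoxide in THF favours the anti course, and reductive elimination before allyl equilibration should keep attack at C5 although it is flanked by quaternary C4. In the same operation the alkene moves to C6=C7, where the target has it, and the two-carbon linker is completed with no auxiliary group to remove.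

Step 24
Reactants: 30 tris-silyl ether
Product: 31 (3S,5aS,6S,7R,9aR)-6-{2-[(1S,3aS,5R,8aS)-1-hydroxy-1,4,4,6-tetramethyl-1,2,3,3a,4,5,8,8a-octahydroazulen-5-yl]ethyl}-2,2,5a,7-tetramethyldecahydro-1-benzoxepine-3,7-diol (target)
Conditions: n-Bu4NF, THF, 50 °C
Reagents that add atoms: none
Why: Fluoride-mediated cleavage of the three silyl ethers under basic, non-ionising conditions should spare the tertiary alcohols and the trisubstituted alkene; no stereocentre is affected.

## Compound list
1 | 2-methylcyclohexane-1,3-dione | CC1C(=O)CCCC1=O | starting material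
2 | acrolein | C=CC=O | starting material
3 | 3-(1-methyl-2,6-dioxocyclohexyl)propanal | CC1(CCC=O)C(=O)CCCC1=O | intermediate
4 | (S)-2-(3-hydroxy-4-methylpent-4-en-1-yl)-2-methylcyclohexane-1,3-dione | O=C1CCCC(=O)C1(C)CC[C@H](O)C(C)=C | intermediate
5 | (S)-2-[3-(tert-butyldimethylsilyloxy)-4-methylpent-4-en-1-yl]-2-methylcyclohexane-1,3-dione | O=C1CCCC(=O)C1(C)CC[C@H](O[Si](C)(C)C(C)(C)C)C(C)=C | intermediate
6 | (2R,3R)-3-hydroxy-2-methyl-2-[(3S)-3-(tert-butyldimethylsilyloxy)-4-methylpent-4-en-1-yl]cyclohexan-1-one | O=C1[C@](C)(CC[C@H](O[Si](C)(C)C(C)(C)C)C(C)=C)[C@H](O)CCC1 | intermediate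
7 | organomercury trifluoroacetate: 8 with one C2 methyl as CH2HgOCOCF3 (C2 epimers) | O=C1[C@]2(C)CC[C@H](O[Si](C)(C)C(C)(C)C)C(C)(C[Hg]OC(=O)C(F)(F)F)O[C@@H]2CCC1 | intermediate (not isolated)
8 | (3S,5aR,9aR)-3-(tert-butyldimethylsilyloxy)-2,2,5a-trimethyloctahydro-1-benzoxepin-6(2H)-one | O=C1[C@]2(C)CC[C@H](O[Si](C)(C)C(C)(C)C)C(C)(C)O[C@@H]2CCC1 | intermediate
9 | 7-methyl derivative of 8 (C7 epimers) | O=C1[C@]2(C)CC[C@H](O[Si](C)(C)C(C)(C)C)C(C)(C)O[C@@H]2CCC1C | intermediate
10 | (3S,5aR,9aR)-3-(tert-butyldimethylsilyloxy)-2,2,5a,7-tetramethyl-2,3,4,5,5a,8,9,9a-octahydro-1-benzoxepin-6-yl trifluoromethanesulfonate | FC(F)(F)S(=O)(=O)OC=1[C@]2(C)CC[C@H](O[Si](C)(C)C(C)(C)C)C(C)(C)O[C@@H]2CCC=1C | intermediate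
11 | tert-butyl{[(3S,5aS,9aR)-6-ethenyl-2,2,5a,7-tetramethyl-2,3,4,5,5a,8,9,9a-octahydro-1-benzoxepin-3-yl]oxy}dimethylsilane | C=CC=1[C@]2(C)CC[C@H](O[Si](C)(C)C(C)(C)C)C(C)(C)O[C@@H]2CCC=1C | intermediate
12 | (3S,5aR,6S,7R,9aR)-6,7-epoxide of 11 (oxirane oxygen cis to the C5a methyl group) | C=C[C@]12[C@]3(C)CC[C@H](O[Si](C)(C)C(C)(C)C)C(C)(C)O[C@@H]3CC[C@@]1(C)O2 | intermediate
13 | (3S,5aS,6S,7R,9aR)-3-(tert-butyldimethylsilyloxy)-6-ethenyl-2,2,5a,7-tetramethyldecahydro-1-benzoxepin-7-ol | C=C[C@H]1[C@]2(C)CC[C@H](O[Si](C)(C)C(C)(C)C)C(C)(C)O[C@@H]2CC[C@@]1(C)O | intermediate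
14 | 7-O-triethylsilyl ether of 13 | C=C[C@H]1[C@]2(C)CC[C@H](O[Si](C)(C)C(C)(C)C)C(C)(C)O[C@@H]2CC[C@@]1(C)O[Si](CC)(CC)CC | intermediate
15 | (4S)-limonene 1,2-oxide (cis/trans mixture) | CC(=C)[C@H]1CCC2(C)OC2C1 | starting material
16 | (3S)-6-oxo-3-(prop-1-en-2-yl)heptanal | O=CC[C@H](CCC(C)=O)C(C)=C | intermediate
17 | (5R)-2-methyl-5-(prop-1-en-2-yl)cyclopent-1-ene-1-carbaldehyde | O=CC1=C(C)CC[C@@H]1C(C)=C | intermediate
18 | [(5R)-2-methyl-5-(prop-1-en-2-yl)cyclopent-1-en-1-yl]methanol | OCC1=C(C)CC[C@@H]1C(C)=C | intermediate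
19 | (5R)-1-(chloromethyl)-2-methyl-5-(prop-1-en-2-yl)cyclopent-1-ene | ClCC1=C(C)CC[C@@H]1C(C)=C | intermediate
20 | 3-methyl-1-[(5R)-2-methyl-5-(prop-1-en-2-yl)cyclopent-1-en-1-yl]but-3-en-2-one | C=C(C)C(=O)CC1=C(C)CC[C@@H]1C(C)=C | intermediate
21 | (3aR)-1,4,4,6-tetramethyl-2,3,3a,4,5,6-hexahydroazulen-7(8H)-one (C6 epimers; alkene C1=C8a) | O=C1CC2=C(C)CC[C@@H]2C(C)(C)CC1C | intermediate
22 | 1,8a-epoxide of 21 (oxirane on the face of the C3a hydrogen) | O=C1C[C@]23O[C@@]2(C)CC[C@@H]3C(C)(C)CC1C | intermediate (not isolated)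
23 | (1S,3aR)-1-hydroxy-1,4,4,6-tetramethyl-2,3,3a,4,5,6-hexahydroazulen-7(1H)-one (alkene C8=C8a) | O=C1C=C2[C@@](C)(O)CC[C@@H]2C(C)(C)CC1C | intermediate
24 | (1S,3aS,8aS)-1-hydroxy-1,4,4,6-tetramethyloctahydroazulen-7(1H)-one (C6 epimers) | O=C1C[C@@H]2[C@@](C)(O)CC[C@@H]2C(C)(C)CC1C | intermediate
25 | bis(triethylsilyl) derivative of 24: 1-O-TES ether and C6=C7 TES enol ether | CC[Si](CC)(CC)OC=1C[C@@H]2[C@@](C)(O[Si](CC)(CC)CC)CC[C@@H]2C(C)(C)CC=1C | intermediate (not isolated)
26 | (1S,3aS,8aS)-1,4,4,6-tetramethyl-1-(triethylsilyloxy)-2,3,3a,4,8,8a-hexahydroazulen-7(1H)-one | O=C1C[C@@H]2[C@@](C)(O[Si](CC)(CC)CC)CC[C@@H]2C(C)(C)C=C1C | intermediate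
27 | (1S,3aS,7R,8aS)-1,4,4,6-tetramethyl-1-(triethylsilyloxy)-1,2,3,3a,4,7,8,8a-octahydroazulen-7-ol | O[C@@H]1C[C@@H]2[C@@](C)(O[Si](CC)(CC)CC)CC[C@@H]2C(C)(C)C=C1C | intermediate
28 | diethyl (1S,3aS,7S,8aS)-1,4,4,6-tetramethyl-1-(triethylsilyloxy)-1,2,3,3a,4,7,8,8a-octahydroazulen-7-yl phosphate | CCOP(=O)(OCC)O[C@H]1C[C@@H]2[C@@](C)(O[Si](CC)(CC)CC)CC[C@@H]2C(C)(C)C=C1C | intermediate
29 | B-alkyl-9-BBN from 14 (9-borabicyclo[3.3.1]nonane on the terminal linker carbon) | C1CCC2CCCC1B2CC[C@H]1[C@]2(C)CC[C@H](O[Si](C)(C)C(C)(C)C)C(C)(C)O[C@@H]2CC[C@@]1(C)O[Si](CC)(CC)CC | intermediate (not isolated)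
30 | tris-silyl ether of the target (3-O-TBS, 7-O-TES, hydroazulene 1-O-TES) | CC1=CC[C@H]2[C@H](CC[C@]2(C)O[Si](CC)(CC)CC)C(C)(C)[C@@H]1CC[C@H]1[C@]2(C)CC[C@H](O[Si](C)(C)C(C)(C)C)C(C)(C)O[C@@H]2CC[C@@]1(C)O[Si](CC)(CC)CC | intermediate
31 | (3S,5aS,6S,7R,9aR)-6-{2-[(1S,3aS,5R,8aS)-1-hydroxy-1,4,4,6-tetramethyl-1,2,3,3a,4,5,8,8a-octahydroazulen-5-yl]ethyl}-2,2,5a,7-tetramethyldecahydro-1-benzoxepine-3,7-diol | CC1=CC[C@H]2[C@H](CC[C@]2(C)O)C(C)(C)[C@@H]1CC[C@H]1[C@]2(C)CC[C@H](O)C(C)(C)O[C@@H]2CC[C@@]1(C)O | target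

## Count and risks
Total: 24 steps. Longest linear sequence: 13 steps (steps 12–22, then 23 and 24; the benzoxepine branch, steps 1–11 then 23 and 24, is equally long).

**Step 23 (key coupling).** What may go wrong: oxidative addition at the neopentylic γ-carbon is slow, so the allylcopper intermediate may equilibrate and couple at the α-carbon C7, or stereospecificity may erode. Fallback, a tethered [3,3] route from 14 and 27 back to 30: cross-metathesis of 14 with acrylic acid (second-generation Hoveyda–Grubbs catalyst) would give the (E)-enoic acid F1, and hydrogenation (H2, Pd/C) the saturated acid F2. Yamaguchi esterification of F2 with the concave-face alcohol 27 would give the allylic ester F3. Ireland–Claisen rearrangement (KN(SiMe3)2, Me3SiCl, THF, −78 → 65 °C, aqueous work-up) would form the C5–C bond suprafacially, on the face of the former C7–O bond, giving the γ,δ-unsaturated acid F4; both carboxyl epimers are acceptable. Acridinium-photocatalysed hydrodecarboxylation (9-mesityl-10-methylacridinium tetrafluoroborate, PhSSPh, blue light) would then give 30.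

**Step 17 (radical ring closure).** What may go wrong: hydrogen-atom quenching of the tertiary radical (net hydrogenation of the isopropenyl group), or hydrogen-atom transfer to the enone, may outrun the slow 7-endo closure. Fallback, from 18 back to 21, generating the same radical by photoredox decarboxylation with no metal hydride present: Mukaiyama hydration of the isopropenyl group of 18 (Co(acac)2, PhSiH3, O2) would give the diol F5. Corey–Kim chlorination of its primary allylic alcohol would give the chloride F6, and carbonylative Stille coupling as in step 16 the hydroxy dienone F7. Acylation of the tertiary alcohol with oxalyl chloride and CsOH work-up would give the cesium oxalate F8. Irradiation with Ir[dF(CF3)ppy]2(dtbbpy)PF6 (cat.) and blue light in aqueous DME would release the tertiary radical by double decarboxylation and close the ring to 21.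

**Step 5 (oxepane closure).** What may go wrong: trifluoroacetate or water may capture the mercurinium ion instead of the hindered ring hydroxyl, or the silyl ether may be lost under the Lewis acidic conditions. Fallback, from 6 back to 8, by intramolecular oxirane opening: mCPBA epoxidation of the 1,1-disubstituted alkene of 6 would give the oxirane F9 (either configuration at the new centre serves). Acid-catalysed 7-exo opening at the tertiary carbon (camphorsulfonic acid, CH2Cl2) would give the hydroxymethyl oxepane F10. Iodination (I2, PPh3, imidazole) would give the iodide F11, and Bu3SnH reduction would return 8.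

## Further compounds
F1 | step 23 | (E)-3-[benzoxepin-6-yl]prop-2-enoic acid from 14 and acrylic acid | OC(=O)/C=C/[C@H]1[C@]2(C)CC[C@H](O[Si](C)(C)C(C)(C)C)C(C)(C)O[C@@H]2CC[C@@]1(C)O[Si](CC)(CC)CC
F2 | step 23 | saturated acid, 3-[benzoxepin-6-yl]propanoic acid | OC(=O)CC[C@H]1[C@]2(C)CC[C@H](O[Si](C)(C)C(C)(C)C)C(C)(C)O[C@@H]2CC[C@@]1(C)O[Si](CC)(CC)CC
F3 | step 23 | allylic ester of F2 with alcohol 27 | O=C(CC[C@H]3[C@]4(C)CC[C@H](O[Si](C)(C)C(C)(C)C)C(C)(C)O[C@@H]4CC[C@@]3(C)O[Si](CC)(CC)CC)O[C@@H]1C[C@@H]2[C@@](C)(O[Si](CC)(CC)CC)CC[C@@H]2C(C)(C)C=C1C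
F4 | step 23 | Ireland–Claisen acid: 30 with a carboxyl group on the linker carbon next to hydroazulene C5 (epimers) | CC1=CC[C@H]2[C@H](CC[C@]2(C)O[Si](CC)(CC)CC)C(C)(C)[C@@H]1C(C(=O)O)C[C@H]1[C@]2(C)CC[C@H](O[Si](C)(C)C(C)(C)C)C(C)(C)O[C@@H]2CC[C@@]1(C)O[Si](CC)(CC)CC
F5 | step 17 | 2-[(1S)-2-(hydroxymethyl)-3-methylcyclopent-2-en-1-yl]propan-2-ol | OCC1=C(C)CC[C@@H]1C(C)(C)O
F6 | step 17 | 2-[(1S)-2-(chloromethyl)-3-methylcyclopent-2-en-1-yl]propan-2-ol | ClCC1=C(C)CC[C@@H]1C(C)(C)O
F7 | step 17 | 1-[(5S)-5-(2-hydroxypropan-2-yl)-2-methylcyclopent-1-en-1-yl]-3-methylbut-3-en-2-one | C=C(C)C(=O)CC1=C(C)CC[C@@H]1C(C)(C)O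
F8 | step 17 | cesium oxalate half-ester of the tertiary alcohol of F7 | C=C(C)C(=O)CC1=C(C)CC[C@@H]1C(C)(C)OC(=O)C(=O)[O-].[Cs+]
F9 | step 5 | oxirane of the 1,1-disubstituted alkene of 6 (epimers at the new centre) | O=C1[C@](C)(CC[C@H](O[Si](C)(C)C(C)(C)C)C2(C)CO2)[C@H](O)CCC1
F10 | step 5 | 8 with one C2 methyl as CH2OH (C2 epimers) | O=C1[C@]2(C)CC[C@H](O[Si](C)(C)C(C)(C)C)C(C)(CO)O[C@@H]2CCC1
F11 | step 5 | 8 with one C2 methyl as CH2I (C2 epimers) | O=C1[C@]2(C)CC[C@H](O[Si](C)(C)C(C)(C)C)C(C)(CI)O[C@@H]2CCC1
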